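**Strategy.** Everything rests on cutting C9 out of ring B (C5–C10, labdane numbering). The decalin is traced back to a cis-hydrindanone whose five-membered ring holds C5, C6, C7, C8 and C10. The key step exploits the sp2 carbon C8 lying beside C9 and quaternary C10. A dibromomethyl carbinol at C8 is converted by n-BuLi into a β-oxido carbenoid. C10 shifts onto the carbenoid carbon, and the six-ring C8=C9 enolate thus released is trapped on its β face by (phenylselanyl)acetaldehyde. One operation enlarges the ring, makes the hindered C9–C10 bond and sets C9 together with C11. A desymmetrising reductive aldol builds the precursor; a B-alkyl Suzuki coupling adds the E-diol arm.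

Key step: step 8

Remark on numbering and stereochemistry: labdane numbering is used for every compound.
- Ring A is C1–C5 plus C10, and ring B is C5–C10.
- C17 is the methylene carbon, C18 the 4-methyl, C19 the ester carbonyl and C20 the 10-methyl. β is the face of C20.
- The target SMILES encodes a cis-fused decalin: 4β-CO2Me, 5β-H, 9β-side chain (9α-H), 10β-CH3 and 13E. In naphthalene numbering this is (1S,4aR,5S,8aS).

Assumption: the sense of induction of the chiral ligand in step 3 cannot be derived a priori. The ligand antipode that gives the (7aS) series is taken.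

Step 1
Reactants: 1 2-methylcyclopentane-1,3-dione; 2 acrolein
Product: 3 3-(1-methyl-2,5-dioxocyclopentyl)propanal
Conditions: H2O, rt
Reagents that add atoms: none
Why: Michael addition of the acidic 1,3-dione carbon (future C10) to acrolein should stop at the mono-adduct because C10 becomes quaternary, and no stereocentre is formed.

Step 2
Reactants: 3 3-(1-methyl-2,5-dioxocyclopentyl)propanal; 4 methyl 2-(triphenyl-λ5-phosphanylidene)propanoate
Product: 5 methyl (E)-2-methyl-5-(1-methyl-2,5-dioxocyclopentyl)pent-2-enoate
Conditions: CH2Cl2, rt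
Reagents that add atoms: none
Why: Wittig olefination with a stabilised ylide should select the aldehyde over the two hindered ring ketones and give the E-enoate (C3=C4).

Step 3
Reactants: 5 methyl (E)-2-methyl-5-(1-methyl-2,5-dioxocyclopentyl)pent-2-enoate
Product: 7 methyl (3aR,4S,7aS)-3a-hydroxy-4,7a-dimethyl-1-oxooctahydro-1H-indene-4-carboxylate (5β-OH 4β-CO2Me 10β-CH3), via phenylsilyl ether 6 (not isolated)
Conditions: Cu(OAc)2·H2O (5 mol %), (R)-DTBM-SEGPHOS (5 mol %, antipode per assumption), PhSiH3 (1.2 equiv), toluene, −20 °C; then 1 M HCl, THF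
Reagents that add atoms: phenylsilane, [SiH3]c1ccccc1 (silicon stays only in 6)
Why: Copper hydride conjugate reduction followed by intramolecular aldol addition (reductive aldol cyclisation, 6-(enolexo)-exo-trig) desymmetrises the dione, in that the chiral bisphosphine on the copper enolate selects one enantiotopic carbonyl (C10 and C5), the tether enforces cis fusion (5-OH cis to C20), and the chelated Zimmerman–Traxler chair places the flat ketene-acetal carbon C19 rather than the methyl on the face of the oxygen and C20 (4β-CO2Me).

Step 4
Reactants: 7 hydroxy keto ester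
Product: 9 methyl (4S,7aS)-4,7a-dimethyl-1-oxo-2,4,5,6,7,7a-hexahydro-1H-indene-4-carboxylate (C5=C6 alkene), via chlorosulfite 8 (not isolated)
Conditions: SOCl2, pyridine, 0 °C
Reagents that add atoms: thionyl chloride, O=S(Cl)Cl (stays only in 8)
Why: E2 dehydration through the chlorosulfite can only go towards C6 because C4 and C10 are quaternary, and the pyridine medium should suppress retro-aldol cleavage and cationic methyl shifts.

Step 5
Reactants: 9 C5=C6 keto ester
Product: 10 methyl (3aS,4S,7aS)-4,7a-dimethyl-1-oxooctahydro-1H-indene-4-carboxylate (cis-hydrindanone with 5β-H)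
Conditions: [Ir(cod)(PCy3)(py)]PF6 (10 mol %), H2 (1–50 bar), CH2Cl2, rt
Reagents that add atoms: none
Why: In this carbonyl-directed homogeneous hydrogenation the cationic iridium centre should bind the allylic 4β-ester carbonyl and deliver H2 to the β face of C5=C6, setting 5β-H, whereas an undirected catalyst would approach anti to C20.

Step 6
Reactants: 10 cis-hydrindanone; 11 dibromomethane
Product: 12 methyl (3aS,4S,7aS)-1-(dibromomethyl)-1-hydroxy-4,7a-dimethyloctahydro-1H-indene-4-carboxylate (C8 epimers)
Conditions: LiN(iPr)2 added to 10 and 11, THF, −78 °C; AcOH quench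
Reagents that add atoms: none
Why: 1,2-Addition of dibromomethyllithium, generated in the presence of the ketone so that it is trapped before it decomposes, should hit the only ketone while the neopentyl ester is inert at −78 °C, and the new C8 centre is erased in step 8.

Step 7
Reactants: 13 benzeneselenenyl chloride; 14 ethyl vinyl ether
Product: 16 (phenylselanyl)acetaldehyde, via α-chloro ether 15 (not isolated)
Conditions: CH2Cl2, −78 to 0 °C; then aq. NaHCO3, THF
Reagents that add atoms: water, O
Why: Electrophilic selenenylation of the enol ether gives the Markovnikov α-chloro ether, whose hydrolysis releases the aldehyde, and no stereocentre is formed.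

Step 8
Reactants: 12 dibromomethyl carbinol; 16 (phenylselanyl)acetaldehyde
Product: 19 methyl 11-hydroxy-8-oxo-12-(phenylselanyl)-13,14,15,16,17-pentanor-5β-labdan-19-oate (9α-H; C11 epimers), via β-oxido carbenoid 17 (not isolated), via lithium enolate 18 (not isolated)
Conditions: n-BuLi (2.05 equiv), THF, −95 °C, warm to 0 °C; recool to −78 °C, 16; AcOH, −78 °C
Reagents that add atoms: n-butyllithium, [Li]CCCC (lithium stays only in 17 and 18)
Why: The first n-BuLi deprotonates the carbinol and the second exchanges one bromine to give carbenoid 17; on warming the alkoxide pushes the C8–C10 σ bond onto the carbenoid carbon (new C9) as LiBr leaves, so C9 is inserted between C8 and C10 and the regiodefined enolate 18 (C8=C9) is set free. This is the known β-oxido carbenoid one-carbon ring enlargement of dibromomethyl carbinols, followed by aldol trapping of the enolate it releases. No ring is closed by cyclisation: the five-membered ring C5–C6–C7–C8–C10 is enlarged to six-membered ring B by a 1,2-shift in which C10 migrates with retention. C9 is set in the aldol addition, because in the half-chair of 18 that keeps C4 equatorial on ring B, C1 is pseudoaxial on the α face and the aldehyde should enter axially from the β face past only H5, placing C11 β (cis to C20), while C11 forms as a mixture that step 9 erases. The step needs migration of C10 rather than C7, which is secured by the cation-like migration terminus that favours the more substituted carbon and by the rotamer that holds the bulky bromine anti to C10, and it needs Br/Li exchange rather than ester attack, which is secured by low temperature, exact stoichiometry and the neopentyl C19 ester. The enolate beside quaternary C10 is not accessible by deprotonation of the ketone, which would go to C7.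

Step 9
Reactants: 19 aldol
Product: 21 methyl 8-oxo-13,14,15,16,17-pentanor-5β-labd-11-en-19-oate (9β-vinyl 9α-H), via mesylate 20 (not isolated)
Conditions: MsCl, Et3N, CH2Cl2, 0 °C
Reagents that add atoms: methanesulfonyl chloride, CS(=O)(=O)Cl (stays only in 20)
Why: In this reductive elimination of a β-hydroxy selenide, mesylation triggers displacement by selenium and chloride strips PhSe+ from the seleniranium ion faster than E1cB loss towards C9, so both C11 epimers should give the terminal vinyl group with C9 untouched.

Step 10
Reactants: 21 vinyl ketone; 11 dibromomethane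
Product: 22 methyl 13,14,15,16-tetranor-5β-labda-8(17),11-dien-19-oate
Conditions: Zn, 11, TiCl4 (pre-aged reagent), THF/CH2Cl2, 0 °C to rt
Reagents that add atoms: none
Why: Takai–Lombardo methylenation uses a non-basic gem-dimetallic reagent that should convert the hindered, easily enolised C8 ketone into the exocyclic methylene without epimerising C9 or conjugating the vinyl group, and it leaves the ester alone.

Step 11
Reactants: 23 but-2-yne-1,4-diol
Product: 25 (Z)-2-iodobut-2-ene-1,4-diol, via alkenyl aluminate 24 (not isolated)
Conditions: NaAlH2(OCH2CH2OMe)2 (2.5 equiv), THF, 0 °C to rt; I2, −78 to 0 °C; aq. potassium sodium tartrate, Na2S2O3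
Reagents that add atoms: iodine, II; sodium bis(2-methoxyethoxy)aluminium dihydride, [Na+].[H][Al-]([H])(OCCOC)OCCOC (aluminium stays only in 24)
Why: Alkoxide-directed trans-hydroalumination of the propargylic diol followed by iodinolysis with retention should give the iodide whose two CH2OH groups are trans, which is the geometry needed at C13=C14.

Step 12
Reactants: 22 diene ester; 25 (Z)-2-iodobut-2-ene-1,4-diol
Product: 27 methyl 15,16-dihydroxy-5β-labda-8(17),13E-dien-19-oate (target), via B-alkyl borane 26 (not isolated)
Conditions: 9-BBN-H (1.1 equiv), THF, 0 °C to rt; then 25, PdCl2(dppf) (5 mol %), AsPh3, Cs2CO3, DMF/H2O, rt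
Reagents that add atoms: 9-borabicyclo[3.3.1]nonane, [H]B1C2CCCC1CCC2 (boron stays only in 26)
Why: Hydroboration should pick the monosubstituted vinyl group over the C8 methylene, which is screened by C1 on one face and by the C9 substituent on the other, and the B-alkyl Suzuki–Miyaura coupling joins C12 to C13 with retention of alkene geometry while tolerating free hydroxyl groups.

**Compound list**

1 | 2-methylcyclopentane-1,3-dione | CC1C(=O)CCC1=O | starting material
2 | acrolein | C=CC=O | starting material
3 | 3-(1-methyl-2,5-dioxocyclopentyl)propanal | CC1(CCC=O)C(=O)CCC1=O | intermediate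
4 | methyl 2-(triphenyl-λ5-phosphanylidene)propanoate | COC(=O)C(C)=P(c1ccccc1)(c1ccccc1)c1ccccc1 | starting material
5 | methyl (E)-2-methyl-5-(1-methyl-2,5-dioxocyclopentyl)pent-2-enoate | COC(=O)/C(C)=C/CCC1(C)C(=O)CCC1=O | intermediate
6 | 5-O-phenylsilyl ether of 7 | O=C1CC[C@@]2(O[SiH2]c3ccccc3)[C@]1(C)CCC[C@]2(C)C(=O)OC | intermediate
7 | methyl (3aR,4S,7aS)-3a-hydroxy-4,7a-dimethyl-1-oxooctahydro-1H-indene-4-carboxylate | O=C1CC[C@@]2(O)[C@]1(C)CCC[C@]2(C)C(=O)OC | intermediate
8 | chlorosulfite of 7 | O=C1CC[C@@]2(OS(=O)Cl)[C@]1(C)CCC[C@]2(C)C(=O)OC | intermediate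
9 | methyl (4S,7aS)-4,7a-dimethyl-1-oxo-2,4,5,6,7,7a-hexahydro-1H-indene-4-carboxylate | O=C1CC=C2[C@]1(C)CCC[C@]2(C)C(=O)OC | intermediate
10 | methyl (3aS,4S,7aS)-4,7a-dimethyl-1-oxooctahydro-1H-indene-4-carboxylate | O=C1CC[C@H]2[C@]1(C)CCC[C@]2(C)C(=O)OC | intermediate
11 | dibromomethane | BrCBr | starting material
12 | methyl (3aS,4S,7aS)-1-(dibromomethyl)-1-hydroxy-4,7a-dimethyloctahydro-1H-indene-4-carboxylate (C8 epimers) | OC1(C(Br)Br)CC[C@H]2[C@]1(C)CCC[C@]2(C)C(=O)OC | intermediate
13 | benzeneselenenyl chloride | Cl[Se]c1ccccc1 | starting material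
14 | ethyl vinyl ether | C=COCC | starting material
15 | 1-chloro-1-ethoxy-2-(phenylselanyl)ethane | CCOC(Cl)C[Se]c1ccccc1 | intermediate
16 | (phenylselanyl)acetaldehyde | O=CC[Se]c1ccccc1 | intermediate
17 | lithium β-oxido carbenoid from 12 | [Li]OC1(C([Li])Br)CC[C@H]2[C@]1(C)CCC[C@]2(C)C(=O)OC | intermediate
18 | lithium C8=C9 enolate of methyl 8-oxo-11,12,13,14,15,16,17-heptanor-5β-labdan-19-oate | [Li]OC=1CC[C@H]2[C@](C)(CCC[C@]2(C)C(=O)OC)C=1 | intermediate
19 | methyl 11-hydroxy-8-oxo-12-(phenylselanyl)-13,14,15,16,17-pentanor-5β-labdan-19-oate (9α-H, C11 epimers) | O=C1CC[C@H]2[C@](C)(CCC[C@]2(C)C(=O)OC)[C@H]1C(O)C[Se]c1ccccc1 | intermediate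
20 | 11-O-mesylate of 19 | O=C1CC[C@H]2[C@](C)(CCC[C@]2(C)C(=O)OC)[C@H]1C(OS(C)(=O)=O)C[Se]c1ccccc1 | intermediate
21 | methyl 8-oxo-13,14,15,16,17-pentanor-5β-labd-11-en-19-oate (9α-H) | O=C1CC[C@H]2[C@](C)(CCC[C@]2(C)C(=O)OC)[C@H]1C=C | intermediate
22 | methyl 13,14,15,16-tetranor-5β-labda-8(17),11-dien-19-oate (9α-H) | C=C1CC[C@H]2[C@](C)(CCC[C@]2(C)C(=O)OC)[C@H]1C=C | intermediate
23 | but-2-yne-1,4-diol | OCC#CCO | starting material
24 | disodium cyclic alkenyl aluminate (idealised) | [Na+].[Na+].[H][Al-](OCCOC)(OCCOC)OCC1=CCO[Al-]1(OCCOC)OCCOC | intermediate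
25 | (Z)-2-iodobut-2-ene-1,4-diol | OC/C(I)=C/CO | intermediate
26 | 12-(9-borabicyclo[3.3.1]nonan-9-yl) adduct of 22 | C=C1CC[C@H]2[C@](C)(CCC[C@]2(C)C(=O)OC)[C@H]1CCB1C2CCCC1CCC2 | intermediate
27 | methyl (1S,4aR,5S,8aS)-5-[(3E)-5-hydroxy-3-(hydroxymethyl)pent-3-en-1-yl]-1,4a-dimethyl-6-methylidenedecahydronaphthalene-1-carboxylate | C=C1CC[C@H]2[C@](C)(CCC[C@]2(C)C(=O)OC)[C@H]1CC/C(=C\CO)CO | target

**Step count.** Total step count: 12. Longest linear sequence: 10 (steps 1–6, 8, 9, 10, 12).

**Steps most likely to fail**

1. **Step 8.**
   - What may go wrong: the carbenoid may rearrange with migration of C7 in place of C10. The enolate may be quenched by proton transfer from the enolisable aldehyde. Face selectivity of the aldol addition may erode through retro-aldol equilibration.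
   - Fallback: it sets out from 10 and comes back at enolate 18, and so at 19. It replaces the carbenoid by a cationic pinacol-type shift. Addition of LiCH(SPh)2 to 10 (THF, −78 °C) gives the bis(phenylthio)methyl carbinol F1. (CuOTf)2·C6H6 with iPr2NEt in benzene abstracts one thiolate, and the sulfur-stabilised cation draws over the more substituted carbon C10 to give the ring-enlarged 9-(phenylthio) 8-ketone F2. Two equivalents of lithium naphthalenide (THF, −78 °C) cleave the C9–S bond reductively to the same regiodefined enolate 18. This is trapped with 16 as in the main route.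

2. **Step 3.**
   - What may go wrong: selection between the enantiotopic carbonyl groups may be poor. Closure of the tetrasubstituted copper enolate onto the hindered ketone may be sluggish, so that simple conjugate reduction or ketone hydrosilylation takes over.
   - Fallback: it sets out from 5 and comes back at 7. It separates the asymmetric event from the ring closure. Transfer hydrogenation with RuCl(p-cymene)(TsDPEN) in HCO2H/Et3N, with the catalyst enantiomer chosen to set C10 as in 7, reduces one enantiotopic ketone (future C8) to the hydroxy ketone enoate F3. Reductive aldol cyclisation with [(Ph3P)CuH]6 in toluene onto the single remaining ketone gives the 5β,8-diol F4 under substrate control. Dess–Martin periodinane oxidises only the secondary alcohol, giving 7.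

3. **Step 5.**
   - What may go wrong: hydrogen may be delivered to the α face if the ester binds iridium too weakly. The catalyst may also fail to turn over on the alkene flanked by two quaternary carbons.
   - Fallback: it sets out from 9 and comes back at 10. It installs a stronger directing group. NaBH4 in MeOH at 0 °C attacks the C8 ketone from the α face, anti to C20, and gives the 8β-alcohol F5. Hydroxyl-directed hydrogenation with [Ir(cod)(PCy3)(py)]PF6 in CH2Cl2, now steered by both the 8β-OH and the 4β-ester, gives the saturated cis-fused alcohol F6. Dess–Martin periodinane returns ketone 10.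

**Further compounds**

F1 | step 8 | methyl 1-[bis(phenylthio)methyl]-1-hydroxy-4,7a-dimethyloctahydro-1H-indene-4-carboxylate (C8 epimers) | OC1(C(Sc3ccccc3)Sc3ccccc3)CC[C@H]2[C@]1(C)CCC[C@]2(C)C(=O)OC
F2 | step 8 | methyl 8-oxo-9-(phenylthio)-11,12,13,14,15,16,17-heptanor-5β-labdan-19-oate (C9 epimers) | O=C1CC[C@H]2[C@](C)(CCC[C@]2(C)C(=O)OC)C1Sc1ccccc1
F3 | step 3 | methyl (E)-5-(2-hydroxy-1-methyl-5-oxocyclopentyl)-2-methylpent-2-enoate (C10 as in 7, carbinol centre of no consequence) | COC(=O)/C(C)=C/CC[C@]1(C)C(O)CCC1=O
F4 | step 3 | methyl 1,3a-dihydroxy-4,7a-dimethyloctahydro-1H-indene-4-carboxylate (5β-OH, 4β-CO2Me, 10β-CH3) | OC1CC[C@@]2(O)[C@]1(C)CCC[C@]2(C)C(=O)OC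
F5 | step 5 | methyl 1β-hydroxy-4,7a-dimethyl-2,4,5,6,7,7a-hexahydro-1H-indene-4-carboxylate (8β-OH, C5=C6) | O[C@H]1CC=C2[C@]1(C)CCC[C@]2(C)C(=O)OC
F6 | step 5 | methyl 1β-hydroxy-4,7a-dimethyloctahydro-1H-indene-4-carboxylate (8β-OH, 5β-H) | O[C@H]1CC[C@H]2[C@]1(C)CCC[C@]2(C)C(=O)OC
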